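**Plan**

- Retrosynthesis: the two benzoate C–O bonds are cut first (acylation of a C7/C2 diol), then the ring bond C1–C2 with the C4–O bond to C7 restored, then the C2–O bond (enol ether coupling) and the C2–C3 bond (olefination of a glucose C6 aldehyde).
- Feature: with the ring numbered C1 (quaternary carbinol carrying C7H2OBz), C2 (CHOBz), C3=C4, C5 and C6 (CHOH), the vicinal pair C1/C2 next to the C3=C4 alkene is a Claisen retron. C7 was a lactone carbonyl bound through oxygen to C4, so the precursor is a δ-lactone (ring C7–C1–C6–C5–C4–O) with an (E)-2-alkoxyvinyl group on C4.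
- Forward: a D-glucose thioglycoside supplies C7, C1, C6, C5, C4, C3 (sugar C1 to C6). C2 is added by Takai olefination with CHI3 and O2 by copper-catalysed coupling with 4-methoxybenzyl alcohol; the pyranose ring is then oxidised to the δ-lactone, and step 10 converts that ring into the only carbocycle.
- Stereochemistry: C6 and C5 are sugar C3 and C4, carried unchanged. C1 and C2 are set in step 10 by the enforced boat transition state, from the configuration of sugar C5 (which becomes the sp2 carbon C4) and the E geometry of the enol ether.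
- End game: acid to C7 alcohol, PMB removal, benzoylation of O7 and O2, removal of three silyl ethers.

Key step: step 10

Abbreviations: TBS = tert-butyldimethylsilyl, PMB = 4-methoxybenzyl, Bz = benzoyl. Carbocycles are numbered as in the plan; sugars use carbohydrate numbering.

Assumption: lactols 7 and 11 form as anomeric mixtures and silyl glycosides 8 and 10 are drawn as the β-anomers expected from silylation of the equilibrating lactol; the anomeric configuration disappears in step 9 and has no bearing on the route.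

**Step 1**
Reactants: 1 phenyl 1-thio-β-D-glucopyranoside
Product: 2 phenyl 2,3,4,6-tetra-O-TBS-1-thio-β-D-glucopyranoside
Conditions: TBSOTf (excess), pyridine, DMAP, 60 °C
Reagents that add atoms: tert-butyldimethylsilyl triflate, CC(C)(C)[Si](C)(C)OS(=O)(=O)C(F)(F)F
Why: Silyl ether formation with the silyl triflate in warm pyridine is the established way to silylate all four hydroxyls of a thioglucoside, the crowded secondary ones included, and it touches neither the thioglycoside nor any stereocentre.

**Step 2**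
Reactants: 2 phenyl 2,3,4,6-tetra-O-TBS-1-thio-β-D-glucopyranoside
Product: 3 phenyl 2,3,4-tri-O-TBS-1-thio-β-D-glucopyranoside
Conditions: HF·pyridine, pyridine, THF, 0 °C
Reagents that add atoms: none
Why: Selective desilylation, since buffered HF·pyridine cleaves the unhindered primary silyl ether far faster than the three crowded secondary ones and so frees only O6.

**Step 3**
Reactants: 3 phenyl 2,3,4-tri-O-TBS-1-thio-β-D-glucopyranoside
Product: 4 phenyl 2,3,4-tri-O-TBS-1-thio-β-D-gluco-hexodialdo-1,5-pyranoside (C6 aldehyde)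
Conditions: Dess–Martin periodinane, pyridine, CH2Cl2, 0 °C to rt; crude aldehyde used at once
Reagents that add atoms: none
Why: Dess–Martin oxidation needs no base, so the aldehyde, which has an acidic hydrogen at C5 and a silyloxy group at C4, should form without epimerisation or β-elimination, and the sulfide is not oxidised under these buffered conditions.

**Step 4**
Reactants: 4 phenyl 2,3,4-tri-O-TBS-1-thio-β-D-gluco-hexodialdo-1,5-pyranoside; 5 iodoform
Product: 6 phenyl (E)-2,3,4-tri-O-TBS-6,7-dideoxy-7-iodo-1-thio-β-D-gluco-hept-6-enopyranoside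
Conditions: CrCl2, CHI3, THF/1,4-dioxane, 0 °C to rt
Reagents that add atoms: none
Why: Takai olefination, in which the geminal dichromium species from CHI3 and CrCl2 adds to the aldehyde and eliminates to the (E)-alkenyl iodide (the new carbon is the later C2); the medium is not basic and tolerates silyl ethers and the thioglycoside.

**Step 5**
Reactants: 6 phenyl (E)-2,3,4-tri-O-TBS-6,7-dideoxy-7-iodo-1-thio-β-D-gluco-hept-6-enopyranoside
Product: 7 (E)-2,3,4-tri-O-TBS-6,7-dideoxy-7-iodo-D-gluco-hept-6-enopyranose (lactol, anomeric mixture)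
Conditions: NBS, acetone/H2O (9:1), 0 °C
Reagents that add atoms: water, O
Why: Thioglycoside hydrolysis, in which NBS brominates sulfur and water captures the oxocarbenium ion; silyl ethers and the alkenyl iodide survive, which is the reason a thioglycoside and not a methyl glycoside is carried to this point, and the new anomeric centre forms as a mixture that does not matter.

**Step 6**
Reactants: 7 (E)-2,3,4-tri-O-TBS-6,7-dideoxy-7-iodo-D-gluco-hept-6-enopyranose
Product: 8 tert-butyldimethylsilyl (E)-2,3,4-tri-O-TBS-6,7-dideoxy-7-iodo-β-D-gluco-hept-6-enopyranoside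
Conditions: TBSCl, imidazole, DMF, rt
Reagents that add atoms: tert-butyldimethylsilyl chloride, CC(C)(C)[Si](C)(C)Cl
Why: Silyl ether formation at the hemiacetal hydroxyl masks the lactol as a base-stable silyl glycoside for the coupling; silylation of the equilibrating lactol should favour the equatorial β-anomer, and either anomer would serve.

**Step 7**
Reactants: 8 tert-butyldimethylsilyl (E)-2,3,4-tri-O-TBS-6,7-dideoxy-7-iodo-β-D-gluco-hept-6-enopyranoside; 9 4-methoxybenzyl alcohol
Product: 10 tert-butyldimethylsilyl (E)-2,3,4-tri-O-TBS-6,7-dideoxy-7-(4-methoxybenzyloxy)-β-D-gluco-hept-6-enopyranoside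
Conditions: CuI (10 mol %), 3,4,7,8-tetramethyl-1,10-phenanthroline (20 mol %), Cs2CO3, toluene, 80 °C
Reagents that add atoms: none
Why: Copper-catalysed Ullmann-type C–O coupling of an alkenyl iodide with a primary alcohol proceeds with retention of alkene geometry and should give the (E)-enol ether; it is placed at the silyl glycoside stage because the later lactone, with its acidic C–H and β-silyloxy group, would not survive hot carbonate.

**Step 8**
Reactants: 10 tert-butyldimethylsilyl (E)-2,3,4-tri-O-TBS-6,7-dideoxy-7-(4-methoxybenzyloxy)-β-D-gluco-hept-6-enopyranoside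
Product: 11 (E)-2,3,4-tri-O-TBS-6,7-dideoxy-7-(4-methoxybenzyloxy)-D-gluco-hept-6-enopyranose (lactol, anomeric mixture)
Conditions: Bu4NF, AcOH (1:1), THF, −20 to 0 °C
Reagents that add atoms: none
Why: Selective fluoride desilylation, since the anomeric Si–O bond belongs to an acetal oxygen that is a far better leaving group than a secondary alkoxide, so acetic acid-buffered fluoride at low temperature should cleave it alone; the buffer also suppresses silyl migration and keeps the enol ether away from strong acid or base.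

**Step 9**
Reactants: 11 (E)-2,3,4-tri-O-TBS-6,7-dideoxy-7-(4-methoxybenzyloxy)-D-gluco-hept-6-enopyranose
Product: 12 (E)-2,3,4-tri-O-TBS-6,7-dideoxy-7-(4-methoxybenzyloxy)-D-gluco-hept-6-enono-1,5-lactone (δ-lactone ring C7–C1–C6–C5–C4–O, PMB enol ether on C4)
Conditions: Dess–Martin periodinane, pyridine, CH2Cl2, rt
Reagents that add atoms: none
Why: Dess–Martin oxidation of a lactol to the δ-lactone under pyridine buffering is mild enough for the enol ether and for the allylic acyloxy unit of the product; the anomeric carbon becomes the carbonyl carbon C7.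

**Step 10**
Reactants: 12 (E)-2,3,4-tri-O-TBS-6,7-dideoxy-7-(4-methoxybenzyloxy)-D-gluco-hept-6-enono-1,5-lactone
Product: 15 1,5,6-tris(TBS-oxy)-2-(PMB-oxy)cyclohex-3-ene-1-carboxylic acid (carboxyl cis to O2 and O5; trans to O6), via endocyclic trimethylsilyl ketene acetal 13 (not isolated), via trimethylsilyl ester 14 (not isolated)
Conditions: KN(SiMe3)2, Me3SiCl, Et3N, THF, −78 °C; then toluene, 80 °C; then aq. citric acid, rt
Reagents that add atoms: chlorotrimethylsilane, C[Si](C)(C)Cl (its silyl group is present in 13 and 14 only; acid 15 keeps none of it)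
Why: KN(SiMe3)2 removes the C1 hydrogen of lactone 12 with Me3SiCl already present, so the enolate is silylated at once to ketene acetal 13, an allyl vinyl ether (C1=C7–O–C4–C3=C2) that undergoes a concerted [3,3]-sigmatropic shift to silyl ester 14, which is hydrolysed to acid 15 on work-up. The closest known reaction type is the Ireland–Claisen rearrangement of silyl ketene acetals of 6-alkenyl δ-lactones to cyclohexenecarboxylic acids, together with its dioxanone-to-dihydropyran counterpart. The cyclohexene ring C1–C6 closes by C1–C2 bond formation across the lactone ring while the C4–O bond opens it, through a bicyclo[2.2.2]-like boat array that is the only one open because the C6–C5 tether holds C1 and the ring oxygen cis on the ketene acetal. At C1 the carboxyl carbon C7 is delivered to the ring face from which oxygen leaves C4, so the configuration of C4 (sugar C5) places C7 cis to O5 and trans to O6, and at C2 the E geometry of the enol ether in the boat places O2 cis to C7. The step needs silylation and rearrangement to outrun β-elimination of the C6 silyloxy group, which is secured by trapping the enolate in situ at −78 °C, by the poor leaving-group ability of a silyloxide and by the donor oxygens on C7, C1 and C2 that accelerate the shift.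

**Step 11**
Reactants: 15 1,5,6-tris(TBS-oxy)-2-(PMB-oxy)cyclohex-3-ene-1-carboxylic acid
Product: 16 [1,5,6-tris(TBS-oxy)-2-(PMB-oxy)cyclohex-3-en-1-yl]methanol (configuration unchanged)
Conditions: LiAlH4, THF, 0 °C to rt; aq. KNaC4H4O6 (potassium sodium tartrate) work-up
Reagents that add atoms: none
Why: LiAlH4 reduction of a carboxylic acid to the primary alcohol leaves silyl ethers, the PMB ether and the isolated alkene alone and affects no stereocentre; the non-basic tartrate work-up avoids silyl migration to the new hydroxyl.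

**Step 12**
Reactants: 16 [1,5,6-tris(TBS-oxy)-2-(PMB-oxy)cyclohex-3-en-1-yl]methanol
Product: 17 1-(hydroxymethyl)-1,5,6-tris(TBS-oxy)cyclohex-3-en-2-ol (C7 and C2 hydroxyls free)
Conditions: DDQ, CH2Cl2/pH 7 buffer, 0 °C
Reagents that add atoms: none
Why: Oxidative cleavage of the PMB ether with DDQ (benzylic hydride abstraction, then hydrolysis of the oxocarbenium ion) frees O2 while silyl ethers stay; water and low temperature are there to prevent anisylidene acetal formation with the C7 hydroxyl and oxidation of the allylic alcohol.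

**Step 13**
Reactants: 17 1-(hydroxymethyl)-1,5,6-tris(TBS-oxy)cyclohex-3-en-2-ol
Product: 18 2-benzoyloxy-1-(benzoyloxymethyl)-1,5,6-tris(TBS-oxy)cyclohex-3-ene
Conditions: BzCl, pyridine, DMAP, CH2Cl2, 0 °C to rt
Reagents that add atoms: benzoyl chloride, O=C(Cl)c1ccccc1
Why: DMAP-catalysed acylation with benzoyl chloride esterifies the primary C7 hydroxyl and the secondary allylic C2 hydroxyl, the only free hydroxyls, while O1, O5 and O6 remain silylated.

**Step 14**
Reactants: 18 2-benzoyloxy-1-(benzoyloxymethyl)-1,5,6-tris(TBS-oxy)cyclohex-3-ene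
Product: 19 (1S,2S,5R,6S)-2-benzoyloxy-1-(benzoyloxymethyl)cyclohex-3-ene-1,5,6-triol (CNP0141358.1)
Conditions: HF·pyridine, THF, 0 °C to rt
Reagents that add atoms: none
Why: Fluoride desilylation with HF·pyridine should remove the three silyl ethers, the tertiary one included, under mildly acidic conditions in which benzoates neither hydrolyse nor migrate.

**Compound list**

1 | phenyl 1-thio-β-D-glucopyranoside | c1ccccc1S[C@@H]1O[C@H](CO)[C@@H](O)[C@H](O)[C@H]1O | starting material
2 | phenyl 2,3,4,6-tetra-O-TBS-1-thio-β-D-glucopyranoside | c1ccccc1S[C@@H]1O[C@H](CO[Si](C)(C)C(C)(C)C)[C@@H](O[Si](C)(C)C(C)(C)C)[C@H](O[Si](C)(C)C(C)(C)C)[C@H]1O[Si](C)(C)C(C)(C)C | intermediate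
3 | phenyl 2,3,4-tri-O-TBS-1-thio-β-D-glucopyranoside | c1ccccc1S[C@@H]1O[C@H](CO)[C@@H](O[Si](C)(C)C(C)(C)C)[C@H](O[Si](C)(C)C(C)(C)C)[C@H]1O[Si](C)(C)C(C)(C)C | intermediate
4 | phenyl 2,3,4-tri-O-TBS-1-thio-β-D-gluco-hexodialdo-1,5-pyranoside | c1ccccc1S[C@@H]1O[C@H](C=O)[C@@H](O[Si](C)(C)C(C)(C)C)[C@H](O[Si](C)(C)C(C)(C)C)[C@H]1O[Si](C)(C)C(C)(C)C | intermediate
5 | iodoform | IC(I)I | starting material
6 | phenyl (E)-2,3,4-tri-O-TBS-6,7-dideoxy-7-iodo-1-thio-β-D-gluco-hept-6-enopyranoside | c1ccccc1S[C@@H]1O[C@H](/C=C/I)[C@@H](O[Si](C)(C)C(C)(C)C)[C@H](O[Si](C)(C)C(C)(C)C)[C@H]1O[Si](C)(C)C(C)(C)C | intermediate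
7 | (E)-2,3,4-tri-O-TBS-6,7-dideoxy-7-iodo-D-gluco-hept-6-enopyranose (anomeric mixture) | OC1O[C@H](/C=C/I)[C@@H](O[Si](C)(C)C(C)(C)C)[C@H](O[Si](C)(C)C(C)(C)C)[C@H]1O[Si](C)(C)C(C)(C)C | intermediate
8 | tert-butyldimethylsilyl (E)-2,3,4-tri-O-TBS-6,7-dideoxy-7-iodo-β-D-gluco-hept-6-enopyranoside | CC(C)(C)[Si](C)(C)O[C@@H]1O[C@H](/C=C/I)[C@@H](O[Si](C)(C)C(C)(C)C)[C@H](O[Si](C)(C)C(C)(C)C)[C@H]1O[Si](C)(C)C(C)(C)C | intermediate
9 | 4-methoxybenzyl alcohol | COc1ccc(CO)cc1 | starting material
10 | tert-butyldimethylsilyl (E)-2,3,4-tri-O-TBS-6,7-dideoxy-7-(4-methoxybenzyloxy)-β-D-gluco-hept-6-enopyranoside | CC(C)(C)[Si](C)(C)O[C@@H]1O[C@H](/C=C/OCc2ccc(OC)cc2)[C@@H](O[Si](C)(C)C(C)(C)C)[C@H](O[Si](C)(C)C(C)(C)C)[C@H]1O[Si](C)(C)C(C)(C)C | intermediate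
11 | (E)-2,3,4-tri-O-TBS-6,7-dideoxy-7-(4-methoxybenzyloxy)-D-gluco-hept-6-enopyranose (anomeric mixture) | OC1O[C@H](/C=C/OCc2ccc(OC)cc2)[C@@H](O[Si](C)(C)C(C)(C)C)[C@H](O[Si](C)(C)C(C)(C)C)[C@H]1O[Si](C)(C)C(C)(C)C | intermediate
12 | (E)-2,3,4-tri-O-TBS-6,7-dideoxy-7-(4-methoxybenzyloxy)-D-gluco-hept-6-enono-1,5-lactone | O=C1O[C@H](/C=C/OCc2ccc(OC)cc2)[C@@H](O[Si](C)(C)C(C)(C)C)[C@H](O[Si](C)(C)C(C)(C)C)[C@H]1O[Si](C)(C)C(C)(C)C | intermediate
13 | endocyclic trimethylsilyl ketene acetal of lactone 12 | C[Si](C)(C)OC1=C(O[Si](C)(C)C(C)(C)C)[C@@H](O[Si](C)(C)C(C)(C)C)[C@H](O[Si](C)(C)C(C)(C)C)[C@@H](/C=C/OCc2ccc(OC)cc2)O1 | intermediate (not isolated)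
14 | trimethylsilyl ester of acid 15 | C[Si](C)(C)OC(=O)[C@@]1(O[Si](C)(C)C(C)(C)C)[C@@H](OCc2ccc(OC)cc2)C=C[C@@H](O[Si](C)(C)C(C)(C)C)[C@@H]1O[Si](C)(C)C(C)(C)C | intermediate (not isolated)
15 | 1,5,6-tris(TBS-oxy)-2-(PMB-oxy)cyclohex-3-ene-1-carboxylic acid, carboxyl cis to O2 and O5, trans to O6 | OC(=O)[C@@]1(O[Si](C)(C)C(C)(C)C)[C@@H](OCc2ccc(OC)cc2)C=C[C@@H](O[Si](C)(C)C(C)(C)C)[C@@H]1O[Si](C)(C)C(C)(C)C | intermediate
16 | [1,5,6-tris(TBS-oxy)-2-(PMB-oxy)cyclohex-3-en-1-yl]methanol, configuration as in 15 | OC[C@@]1(O[Si](C)(C)C(C)(C)C)[C@@H](OCc2ccc(OC)cc2)C=C[C@@H](O[Si](C)(C)C(C)(C)C)[C@@H]1O[Si](C)(C)C(C)(C)C | intermediate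
17 | 1-(hydroxymethyl)-1,5,6-tris(TBS-oxy)cyclohex-3-en-2-ol, configuration as in 15 | OC[C@@]1(O[Si](C)(C)C(C)(C)C)[C@@H](O)C=C[C@@H](O[Si](C)(C)C(C)(C)C)[C@@H]1O[Si](C)(C)C(C)(C)C | intermediate
18 | 2-benzoyloxy-1-(benzoyloxymethyl)-1,5,6-tris(TBS-oxy)cyclohex-3-ene, configuration as in 15 | O=C(OC[C@@]1(O[Si](C)(C)C(C)(C)C)[C@@H](OC(=O)c2ccccc2)C=C[C@@H](O[Si](C)(C)C(C)(C)C)[C@@H]1O[Si](C)(C)C(C)(C)C)c1ccccc1 | intermediate
19 | (1S,2S,5R,6S)-2-benzoyloxy-1-(benzoyloxymethyl)cyclohex-3-ene-1,5,6-triol (CNP0141358.1) | O=C(OC[C@@]1(O)[C@@H](OC(=O)c2ccccc2)C=C[C@@H](O)[C@@H]1O)c1ccccc1 | target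

**Count**

Total steps: 14. Longest linear sequence: 14 steps (1 to 19).

**Steps most likely to fail**

Step 10. After deprotonation the C6 silyloxy group may be expelled by β-elimination before the enolate is silylated, or the allylic C4–O bond may ionise so that the ring closes stepwise and the configuration at C1 and C2 erodes. The fallback sets out from lactol 11 and returns at alcohol 16, and it makes no enolate. Lactol 11 would be treated with MsCl and Et3N to give anomeric mesylate F1, which DBU eliminates in the same flask to 2-silyloxy glycal F2 (the pyranose 1,2-ene with the silyloxy group kept on sugar C2). On heating in xylene in a sealed tube its allyl vinyl ether unit should undergo the thermal Claisen rearrangement known for 5-vinyl glycals, through the same boat geometry and with the same C1–C2 bond formed, to cyclohexenecarbaldehyde F3. NaBH4 in MeOH would reduce F3 to 16.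

Step 8. Fluoride may also remove secondary silyl ethers, or the silyl group on sugar O2 may migrate to the anomeric oxygen once the lactol alkoxide is free. The fallback sets out from lactol 7 and returns at lactol 11, and it rests the differentiation on the size of the silyl group instead of on its position. Lactol 7 would be silylated with Et3SiCl and imidazole to anomeric triethylsilyl glycoside F4, which is coupled with 9 under the conditions of step 7 to triethylsilyl enol ether glycoside F5. The triethylsilyl group alone would then be removed with pyridine-buffered HF·pyridine at −20 °C, the reagent that leaves secondary TBS ethers intact in step 2, so that 11 forms without an alkoxide that could carry silyl groups from oxygen to oxygen.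

Step 7. Hot Cs2CO3 may dehydroiodinate the alkenyl iodide to the alkyne, or the caesium alkoxide may attack the anomeric silyl ether. The fallback sets out from iodide 8 and returns at enol ether 10, and it replaces the hot basic coupling by an oxidative coupling at room temperature. Miyaura borylation of 8 (B2pin2, PdCl2(PPh3)2, KOPh, toluene, 50 °C) would give (E)-alkenyl pinacol boronate F6 with retention of geometry. Chan–Lam-type coupling of F6 with 9 (Cu(OAc)2, Et3N, air, 9 as cosolvent, rt) should then deliver 10.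

**Further compounds**

F1 | step 10 | anomeric methanesulfonate of lactol 11 (anomeric mixture) | CS(=O)(=O)OC1O[C@H](/C=C/OCc2ccc(OC)cc2)[C@@H](O[Si](C)(C)C(C)(C)C)[C@H](O[Si](C)(C)C(C)(C)C)[C@H]1O[Si](C)(C)C(C)(C)C
F2 | step 10 | 2-silyloxy glycal: (E)-1,5-anhydro-2,3,4-tri-O-TBS-6,7-dideoxy-7-(4-methoxybenzyloxy)-D-arabino-hepta-1,6-dienitol | C1=C(O[Si](C)(C)C(C)(C)C)[C@@H](O[Si](C)(C)C(C)(C)C)[C@H](O[Si](C)(C)C(C)(C)C)[C@@H](/C=C/OCc2ccc(OC)cc2)O1
F3 | step 10 | 1,5,6-tris(TBS-oxy)-2-(PMB-oxy)cyclohex-3-ene-1-carbaldehyde, configuration as in 15 | O=C[C@@]1(O[Si](C)(C)C(C)(C)C)[C@@H](OCc2ccc(OC)cc2)C=C[C@@H](O[Si](C)(C)C(C)(C)C)[C@@H]1O[Si](C)(C)C(C)(C)C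
F4 | step 8 | triethylsilyl (E)-2,3,4-tri-O-TBS-6,7-dideoxy-7-iodo-β-D-gluco-hept-6-enopyranoside | CC[Si](CC)(CC)O[C@@H]1O[C@H](/C=C/I)[C@@H](O[Si](C)(C)C(C)(C)C)[C@H](O[Si](C)(C)C(C)(C)C)[C@H]1O[Si](C)(C)C(C)(C)C
F5 | step 8 | triethylsilyl (E)-2,3,4-tri-O-TBS-6,7-dideoxy-7-(4-methoxybenzyloxy)-β-D-gluco-hept-6-enopyranoside | CC[Si](CC)(CC)O[C@@H]1O[C@H](/C=C/OCc2ccc(OC)cc2)[C@@H](O[Si](C)(C)C(C)(C)C)[C@H](O[Si](C)(C)C(C)(C)C)[C@H]1O[Si](C)(C)C(C)(C)C
F6 | step 7 | tert-butyldimethylsilyl (E)-2,3,4-tri-O-TBS-6,7-dideoxy-7-(4,4,5,5-tetramethyl-1,3,2-dioxaborolan-2-yl)-β-D-gluco-hept-6-enopyranoside | CC(C)(C)[Si](C)(C)O[C@@H]1O[C@H](/C=C/B2OC(C)(C)C(C)(C)O2)[C@@H](O[Si](C)(C)C(C)(C)C)[C@H](O[Si](C)(C)C(C)(C)C)[C@H]1O[Si](C)(C)C(C)(C)C
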